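## The problem

The target, (4S,6R)-6-bromo-1-[(1S)-2-bromo-1-chloroethyl]-4-chloro-5,5-dimethylcyclohex-1-ene (15), is one cyclohexene ring carrying four halogens on a C10 skeleton. The atoms are labelled C1 (CMe2), C2 (ring CHCl), C3 (CH2), C4=C5 (ring alkene, C5 substituted), C6 (CHBr), C7 (side-chain CHCl) and C8 (CH2Br). The quaternary C1 is flanked by the ring stereocentres C2 and C6, whose halogens are trans; both are neopentylic, so SN2 substitution there is slow and ionisation invites methyl migration. C6–Br and C7–Cl are both allylic to C4=C5, and C8–Br is primary and β to chlorine. The molecule will therefore not survive strong nucleophiles, bases, free halide at elevated temperature or ionising acids, and halogens should be placed late or by reactions that never make them leaving groups. C2 and C6 can control each other through the ring, but the exocyclic C7 is insulated from them by the sp2 carbon C5 and needs reagent control. The enabling feature is the cyclohexene itself: C4=C5 with the bromine-bearing C6 next to C1 is a [4+2] retron. In it C3=C4–C5=C6 is a diene whose C6 terminus is a vinyl bromide and C1=C2 is an isobutenyl donor alkene, so the C6 bromide can arrive on an sp2 carbon instead of by substitution.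

## Retrosynthesis

**C8–Br.** The primary bromide of 15 is the group most exposed to substitution and is cut first, back to the primary alcohol 14 (Appel bromination). The reverse order (bromine on C8 first, chlorine on C7 afterwards) would require substitution at C7 next to a bromine, where bromonium participation can scramble position and configuration; chlorine on C7 is a poor neighbouring group. The forward reaction must only be mild and non-basic.

**C7–Cl.** The C7–Cl bond of 14 is cut to the terminal vinyl epoxide 12. One functional group then supplies both the C7 chloride (opening with inversion at the allylic carbon) and the C8 oxygen. Direct deoxychlorination of an allylic C7 carbinol would compete with SN2′ attack at C4. The forward step must favour attack at C7 over C8 and proceed with inversion.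

**C7 configuration.** Epoxide 12 is traced through chlorohydrin 11 to the chloromethyl ketone 10. The C7 stereocentre is thereby removed from the precursor and set by a catalyst-controlled ketone reduction, since the ring stereocentres cannot be trusted to direct a reaction at C7. A substrate-controlled methylene transfer to the corresponding enal was judged weaker for that reason.

**C7–C8.** The C7–C8 bond of 10 is cut to the methyl ester 9 and a chloromethyl carbenoid. The ester carbon of the cycloadduct is C7, so one acylation supplies the missing carbon already functionalised.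

**C2–Cl.** The chloride of 9 is cut to the alcohol 8 and its silyl ether 7, with inversion at C2. This is done early, while the molecule carries only one other halogen and no epoxide or free side-chain hydroxyl. It requires 7 to have C2–O cis to C6–Br, so that inversion gives the trans Cl/Br relation.

**Ring (key cut).** Cyclohexene 7 is cut at C1–C6 and C2–C3 into the bromodiene ester 6 and the silyl enol ether 2. This removes the ring, the quaternary centre and both ring stereocentres at once, and it is the only cut that delivers C6–Br without substitution at a neopentylic allylic carbon. The forward reaction must be regioselective (CMe2 to C6), endo with respect to the silyloxy group, and face-selective under a chiral Lewis acid.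

**Fragments.** Diene 6 is cut at the C4–C5 bond into methyl (E)-3-bromo-2-iodoacrylate 4 and tributyl(vinyl)stannane 5; 4 comes from methyl propiolate 3 by addition of IBr. Enol ether 2 comes from isobutyraldehyde 1. Both fragments are two steps or fewer from commercial materials.

## Roads not taken

**Alternative 1: chromium-mediated closure of C5–C6.** The cut is C5–C6. An open-chain (Z)-alkenyl iodide bearing an aldehyde would be treated with CrCl2 and catalytic NiCl2, so that the alkenylchromium species adds to the aldehyde and forms the ring and the C6 carbinol of A1.
- Merits: this ring closure is an established reaction class that tolerates alkyl chlorides and acetals, and it is a safer key step than the one chosen here. C2–Cl and the C7 oxygen are fixed before cyclisation, so C7 is secured earlier.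
- Weak points: C6 arrives as an alcohol and must become a bromide by substitution at a centre that is both neopentylic and allylic, where SN2 is slow and SN2′ and ionisation compete. In A1 the hydroxyl sits on the face bromine must finally occupy, so the exchange would need overall retention or the other carbinol epimer. The open-chain precursor (quaternary carbon, adjacent secondary chloride, trisubstituted Z-alkenyl iodide) needs a long linear sequence, and the dioxolane still has to be turned into C7–Cl and C8–Br.
- Comparison: the chosen plan sets against this a C6 bromide made without substitution and a ring assembled from two short fragments. It pays with an unprecedented cycloaddition and a later C7 construction.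

**Alternative 2: anodic manganese radical cyclisation with chlorine-atom capture.** The cuts are C3–C4 and C2–Cl. With catalytic MnCl2 and LiCl in an undivided cell, a β-keto ester would be oxidised by anodically formed trivalent manganese chloride to the C4 radical. This closes 6-endo onto C3, and the C2 radical takes chlorine from the metal chloride to give A2.
- Merits: the neopentylic C2 chloride is made by atom transfer, not by substitution. In this respect it is better than the chosen route, whose step 6 is exactly that substitution. Ring and C–Cl are formed together from cheap reagents.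
- Weak points: in A2 the ester sits on C4 and a carbonyl on C5, so the ester must be excised and the whole C7–C8 chain attached to C5 afterwards. C6 is again an oxygen that must become bromide at a neopentylic centre, again on the face bromine must occupy. The C2 configuration depends only on substrate-controlled chlorine transfer, and 5-exo closure competes.
- Comparison: the chosen plan sets against the easier C2 chloride that C6–Br and the C7 carbon are both in place after its key step.

**Alternative 3: ring-closing enyne metathesis.** The cut is C4=C5. An acyclic 1,7-enyne already carrying C6–Br and C2–Cl would be closed with the second-generation Grubbs catalyst under ethene, transferring the alkene CH2 to C7 and giving the vinylcyclohexene A3.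
- Merits: enyne metathesis is catalytic, tolerant of alkyl halides and far better precedented than the cycloaddition chosen here. Both ring halogens are settled before the ring exists.
- Weak points: both halogens must be installed on the open chain by substitution next to the quaternary carbon, and the C6 bromide is propargylic there, open to SN2′ formation of a bromoallene. A3 is a 1,3-diene whose vinyl group must then be bromochlorinated with site selectivity (vinyl against ring alkene), 1,2- against 1,4-addition, and face selectivity at C7 with no directing group.
- Comparison: the chosen plan has a riskier ring-forming step, but sets C7 by a reagent-controlled ketone reduction and avoids dihalogenation of a diene.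

Key step: step 4

Assumption: the (S)-configured oxazaborolidine is taken to expose the diene face leading to (4R,6R)-7; the antipodal catalyst is equally available and would be used if the sense proves opposite.

Note on descriptors: the CIP descriptor of the bromine-bearing ring carbon reads R in 7 and 8, S in 9–12 and R in 13–15 only because the ranking of its neighbours changes; its spatial arrangement is never altered.

## Route

Step 1
Reactants: 1 isobutyraldehyde
Product: 2 tert-butyldimethyl[(2-methylprop-1-en-1-yl)oxy]silane
Conditions: TBSOTf, Et3N, CH2Cl2, 0 °C → rt
Reagents that add atoms: tert-butyldimethylsilyl trifluoromethanesulfonate, CC(C)(C)[Si](C)(C)OS(=O)(=O)C(F)(F)F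
Why: Soft enolisation and O-silylation of an aldehyde (silyl enol ether formation); there is only one enolisable position and the CMe2 terminus has no E/Z isomerism.

Step 2
Reactants: 3 methyl propiolate
Product: 4 methyl (2E)-3-bromo-2-iodoprop-2-enoate
Conditions: IBr, CH2Cl2, 0 °C → rt, dark
Reagents that add atoms: iodine monobromide, IBr
Why: Interhalogen addition to an alkynoate: the electrophilic iodine goes to the α-carbon and bromide to the β-carbon in an anti sense, as in the known iodochlorination of alkynoates, which should give the E isomer with Br cis to the ester.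

Step 3
Reactants: 4 methyl (2E)-3-bromo-2-iodoprop-2-enoate; 5 tributyl(vinyl)stannane
Product: 6 methyl (2Z)-2-(bromomethylidene)but-3-enoate
Conditions: Pd2(dba)3 (2.5 mol %), AsPh3 (20 mol %), CuI (10 mol %), NMP, rt; rapid filtration through silica/KF, kept cold in solution with BHT and used at once
Reagents that add atoms: none
Why: Stille coupling; oxidative addition of zerovalent palladium into C–I is faster than into C–Br, as exploited in sequential couplings of β-halo-α-iodoacrylates, and occurs with retention, so Br stays cis to the ester (Z by the CIP rules); room temperature limits dimerisation of the diene.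

Step 4
Reactants: 6 methyl (2Z)-2-(bromomethylidene)but-3-enoate; 2 tert-butyldimethyl[(2-methylprop-1-en-1-yl)oxy]silane
Product: 7 methyl (4R,6R)-6-bromo-4-[(tert-butyldimethylsilyl)oxy]-5,5-dimethylcyclohex-1-ene-1-carboxylate
Conditions: (S)-3,3-diphenyl-1-(2-methylphenyl)tetrahydro-1H,3H-pyrrolo[1,2-c][1,3,2]oxazaborole (20 mol %) preactivated with AlBr3 (16 mol %), 2 (2 equiv), CH2Cl2, −78 °C, slow addition of 6
Reagents that add atoms: none
Why: Proposed new method: the boron Lewis acid binds the ester carbonyl of 6 and lowers the diene LUMO, so that the nucleophilic CMe2 carbon of 2 attacks the bromine-bearing β-carbon C6 while the oxygen-bearing carbon C2 bonds to the vinyl terminus C3 in a concerted but strongly asynchronous [4+2] (in the limit a Mukaiyama–Michael addition followed by vinylogous aldol closure of the dienolate onto the silyloxocarbenium ion). The closest known reaction types are the inverse-electron-demand Diels–Alder reactions of 2-alkoxycarbonyl-1,3-dienes and 2-pyrones with enol ethers and the enantioselective [2+2] cycloadditions of silyl enol ethers with acrylates under oxazaborolidine–AlBr3 catalysis; neither has been shown on a 1-bromodiene. The six-membered ring closes suprafacially across C6 and C3 of the s-cis diene, and six-membered closure should win over four-membered closure because bonding at C3 leaves the conjugated C4=C5 ester. C6 takes its configuration from the Z vinyl bromide (bromine outside in the s-cis diene) and from the diene face left open by the catalyst; C2 follows from endo orientation of the silyloxy group, which places O cis to Br. Regiochemistry is secured by the match of the ester-polarised C6 with the oxygen-polarised CMe2 carbon. The bulky silyl group, the halide-free boron acid and the low temperature are meant to suppress silyl transfer and loss of bromide from the transient enolate, and slow addition of 6 to excess 2 holds back diene dimerisation.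

Step 5
Reactants: 7 methyl (4R,6R)-6-bromo-4-[(tert-butyldimethylsilyl)oxy]-5,5-dimethylcyclohex-1-ene-1-carboxylate
Product: 8 methyl (4R,6R)-6-bromo-4-hydroxy-5,5-dimethylcyclohex-1-ene-1-carboxylate
Conditions: HF·pyridine, THF/pyridine, 0 °C → rt
Reagents that add atoms: none
Why: Acidic fluoride desilylation; HF·pyridine is preferred to basic fluoride because the 2-(1-bromoalkyl)enoate is open to SN2′ attack and elimination; no stereocentre is touched.

Step 6
Reactants: 8 methyl (4R,6R)-6-bromo-4-hydroxy-5,5-dimethylcyclohex-1-ene-1-carboxylate
Product: 9 methyl (4S,6S)-6-bromo-4-chloro-5,5-dimethylcyclohex-1-ene-1-carboxylate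
Conditions: PPh3/NCS (premixed), CH2Cl2, 0 → 40 °C
Reagents that add atoms: N-chlorosuccinimide, ClN1C(=O)CCC1=O
Why: Appel-type deoxychlorination through the alkoxyphosphonium chloride ion pair with SN2 inversion at C2, turning the cis O/Br relation into the trans Cl/Br relation of the target; premixing leaves no free phosphine to add to the bromo enoate, and the non-ionising medium guards against methyl migration from C1.

Step 7
Reactants: 9 methyl (4S,6S)-6-bromo-4-chloro-5,5-dimethylcyclohex-1-ene-1-carboxylate
Product: 10 2-chloro-1-[(4S,6S)-6-bromo-4-chloro-5,5-dimethylcyclohex-1-en-1-yl]ethan-1-one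
Conditions: ICH2Cl, MeLi·LiBr, THF/Et2O, −78 °C; AcOH quench at −78 °C
Reagents that add atoms: chloroiodomethane, ClCI
Why: Acylation of chloromethyllithium (formed in situ by iodine–lithium exchange) by an ester; the tetrahedral lithium hemiketal persists at −78 °C and releases the chloromethyl ketone only on acidic quench, which prevents double addition, and carbonyl attack should outrun exchange at the hindered secondary bromide.

Step 8
Reactants: 10 2-chloro-1-[(4S,6S)-6-bromo-4-chloro-5,5-dimethylcyclohex-1-en-1-yl]ethan-1-one
Product: 11 (1R)-2-chloro-1-[(4S,6S)-6-bromo-4-chloro-5,5-dimethylcyclohex-1-en-1-yl]ethan-1-ol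
Conditions: (R)-Me-CBS oxazaborolidine (20 mol %), BH3·SMe2 (0.7 equiv), THF, −20 °C; MeOH quench
Reagents that add atoms: none
Why: CBS reduction; with the cyclohexenyl group as the large and CH2Cl as the small substituent the (R)-catalyst should give the (R)-carbinol at C7 under reagent control, and 1,2-reduction is the normal course for enones.

Step 9
Reactants: 11 (1R)-2-chloro-1-[(4S,6S)-6-bromo-4-chloro-5,5-dimethylcyclohex-1-en-1-yl]ethan-1-ol
Product: 12 (2R)-2-[(4S,6S)-6-bromo-4-chloro-5,5-dimethylcyclohex-1-en-1-yl]oxirane
Conditions: NaH, THF, 0 °C
Reagents that add atoms: none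
Why: Intramolecular Williamson etherification (3-exo-tet) of the chlorohydrin alkoxide; C7 keeps its configuration because its C–O bond is not broken, and the aprotic medium avoids solvolysis of the allylic bromide.

Step 10
Reactants: 12 (2R)-2-[(4S,6S)-6-bromo-4-chloro-5,5-dimethylcyclohex-1-en-1-yl]oxirane
Product: 14 (2S)-2-[(4S,6R)-6-bromo-4-chloro-5,5-dimethylcyclohex-1-en-1-yl]-2-chloroethan-1-ol, via trimethylsilyl ether 13 (not isolated)
Conditions: TMSCl, EtOAc/CH2Cl2, 0 °C; then 10% aq. citric acid, THF, 0 °C
Reagents that add atoms: chlorotrimethylsilane, C[Si](C)(C)Cl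
Why: Chloride opening of a vinyl epoxide under silyl activation occurs at the allylic carbon C7 with SN2 inversion, converting the (R)-epoxide into the (S)-chloride and leaving oxygen on C8; the silyl ether is cleaved by the mild acid.

Step 11
Reactants: 14 (2S)-2-[(4S,6R)-6-bromo-4-chloro-5,5-dimethylcyclohex-1-en-1-yl]-2-chloroethan-1-ol
Product: 15 (4S,6R)-6-bromo-1-[(1S)-2-bromo-1-chloroethyl]-4-chloro-5,5-dimethylcyclohex-1-ene
Conditions: CBr4, PPh3 (added last), CH2Cl2, 0 °C
Reagents that add atoms: carbon tetrabromide, BrC(Br)(Br)Br
Why: Appel bromination of a primary alcohol by SN2 on the alkoxyphosphonium ion; the β-chlorine is a poor neighbouring group, so C7 should not be disturbed, and no stereocentre is created.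

## Compound list

1 | isobutyraldehyde (2-methylpropanal) | CC(C)C=O | starting material
2 | tert-butyldimethyl[(2-methylprop-1-en-1-yl)oxy]silane | CC(C)=CO[Si](C)(C)C(C)(C)C | intermediate
3 | methyl propiolate | C#CC(=O)OC | starting material
4 | methyl (2E)-3-bromo-2-iodoprop-2-enoate | Br/C=C(/I)C(=O)OC | intermediate
5 | tributyl(vinyl)stannane | C=C[Sn](CCCC)(CCCC)CCCC | starting material
6 | methyl (2Z)-2-(bromomethylidene)but-3-enoate | Br/C=C(/C=C)C(=O)OC | intermediate
7 | methyl (4R,6R)-6-bromo-4-[(tert-butyldimethylsilyl)oxy]-5,5-dimethylcyclohex-1-ene-1-carboxylate | CC1(C)[C@H](O[Si](C)(C)C(C)(C)C)CC=C(C(=O)OC)[C@@H]1Br | intermediate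
8 | methyl (4R,6R)-6-bromo-4-hydroxy-5,5-dimethylcyclohex-1-ene-1-carboxylate | CC1(C)[C@H](O)CC=C(C(=O)OC)[C@@H]1Br | intermediate
9 | methyl (4S,6S)-6-bromo-4-chloro-5,5-dimethylcyclohex-1-ene-1-carboxylate | CC1(C)[C@@H](Cl)CC=C(C(=O)OC)[C@@H]1Br | intermediate
10 | 2-chloro-1-[(4S,6S)-6-bromo-4-chloro-5,5-dimethylcyclohex-1-en-1-yl]ethan-1-one | CC1(C)[C@@H](Cl)CC=C(C(=O)CCl)[C@@H]1Br | intermediate
11 | (1R)-2-chloro-1-[(4S,6S)-6-bromo-4-chloro-5,5-dimethylcyclohex-1-en-1-yl]ethan-1-ol | CC1(C)[C@@H](Cl)CC=C([C@@H](O)CCl)[C@@H]1Br | intermediate
12 | (2R)-2-[(4S,6S)-6-bromo-4-chloro-5,5-dimethylcyclohex-1-en-1-yl]oxirane | CC1(C)[C@@H](Cl)CC=C([C@@H]2CO2)[C@@H]1Br | intermediate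
13 | {(2S)-2-[(4S,6R)-6-bromo-4-chloro-5,5-dimethylcyclohex-1-en-1-yl]-2-chloroethoxy}trimethylsilane | CC1(C)[C@@H](Cl)CC=C([C@H](Cl)CO[Si](C)(C)C)[C@@H]1Br | intermediate
14 | (2S)-2-[(4S,6R)-6-bromo-4-chloro-5,5-dimethylcyclohex-1-en-1-yl]-2-chloroethan-1-ol | CC1(C)[C@@H](Cl)CC=C([C@H](Cl)CO)[C@@H]1Br | intermediate
15 | (4S,6R)-6-bromo-1-[(1S)-2-bromo-1-chloroethyl]-4-chloro-5,5-dimethylcyclohex-1-ene | CC1(C)[C@@H](Cl)CC=C([C@H](Cl)CBr)[C@@H]1Br | target

## Step count and risks

Total steps: 11. Longest linear sequence: 10 steps (steps 2–11, from methyl propiolate 3).

**Step 4 (key step).** The most likely failures are a stepwise course and weak face selectivity. In a stepwise course the transient ester enolate could expel bromide, close to a four-membered ring or transfer silicon. Face selectivity is uncertain because the ester binds the boron acid through one point only and C5 lacks the α-hydrogen that organises simple acrylates; exo orientation of the silyloxy group is a further possibility. The fallback uses known reactions and builds the ring by C5–C6 closure instead of cycloaddition; it sets out from 2 and returns at 7.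
- Enol ether 2 adds to trimethyl orthoformate (cat. TMSOTf, CH2Cl2, −78 °C) to give 3,3-dimethoxy-2,2-dimethylpropanal F1.
- A catalytic asymmetric vinylogous Mukaiyama aldol reaction of F1 with [(1-methoxybuta-1,3-dien-1-yl)oxy]trimethylsilane (SiCl4, chiral bisphosphoramide Lewis base) sets the C2 carbinol in methyl (2E,5R)-5-hydroxy-7,7-dimethoxy-6,6-dimethylhept-2-enoate F2.
- Silylation (TBSOTf, 2,6-lutidine) gives methyl (2E,5R)-5-[(tert-butyldimethylsilyl)oxy]-7,7-dimethoxy-6,6-dimethylhept-2-enoate F3.
- Mild acetal hydrolysis (aq. TFA, CH2Cl2) frees methyl (2E,5R)-5-[(tert-butyldimethylsilyl)oxy]-6,6-dimethyl-7-oxohept-2-enoate F4.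
- A phosphine-mediated intramolecular Morita–Baylis–Hillman reaction (PMe3) closes C5–C6 to methyl (4R,6S)-4-[(tert-butyldimethylsilyl)oxy]-6-hydroxy-5,5-dimethylcyclohex-1-ene-1-carboxylate F5; the C6 epimer would be recycled by Mitsunobu inversion.
- Appel bromination (CBr4, PPh3) with inversion at C6 returns 7.

**Step 6.** SN2 displacement at the neopentylic C2 carbinol is slow. Elimination towards C3 to a conjugated diene, or chloride-induced exchange and allylic transposition of the activated C6 bromide, may therefore overtake it. The fallback is a radical deoxychlorination; it sets out from 8 and returns at 9.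
- Acylation of 8 with methyl chlorooxoacetate (Et3N, DMAP) gives methyl (4R,6R)-6-bromo-4-[(2-methoxy-2-oxoacetyl)oxy]-5,5-dimethylcyclohex-1-ene-1-carboxylate F6.
- Selective hydrolysis with CsOH (1 equiv, THF/H2O) gives cesium 2-{[(1R,3R)-3-bromo-4-(methoxycarbonyl)-2,2-dimethylcyclohex-4-en-1-yl]oxy}-2-oxoacetate F7.
- Photoredox oxidation ([Ir(dF(CF3)ppy)2(dtbbpy)]PF6, blue light) with ethyl trichloroacetate as chlorine-atom donor gives 9 through the C2 radical.
- Chlorine transfer should occur anti to the C6 bromine. Because the radical is planar, this path also serves if the cycloaddition delivers the C2 epimer of 7.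

**Step 10.** Opening may go astray by attack at the terminal C8, by SN2′ attack at C4, or by partial ionisation with erosion of the C7 configuration, since the allylic cation is stabilised by the trisubstituted alkene. The fallback avoids the epoxide; it sets out from 9 and returns at 15.
- Ester 9 is acylated with bromomethyllithium (CH2Br2, MeLi·LiBr, −78 °C) to 2-bromo-1-[(4S,6S)-6-bromo-4-chloro-5,5-dimethylcyclohex-1-en-1-yl]ethan-1-one F8.
- (R)-Me-CBS reduction gives (1R)-2-bromo-1-[(4S,6S)-6-bromo-4-chloro-5,5-dimethylcyclohex-1-en-1-yl]ethan-1-ol F9.
- Invertive chlorination of the allylic alcohol with PPh3/hexachloroacetone (CH2Cl2, 0 °C) gives 15 directly.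
- This is two steps shorter, but participation of the neighbouring bromine is the known hazard, which is why it is held in reserve.

**Step 3.** Oxidative addition may also occur at the conjugatively activated β C–Br bond, the alkene geometry may drift, and the diene may dimerise during removal of tin residues. The fallback needs neither palladium nor tin and also bypasses step 2; it sets out from 3 and returns at 6.
- A MgBr2·OEt2-mediated bromo-aldol reaction of 3 with acetaldehyde (bromide conjugate addition, capture of the allenolate, kinetic Z product at low temperature) gives racemic methyl (2Z)-2-(bromomethylidene)-3-hydroxybutanoate F10.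
- Mesylation (MsCl, Et3N) gives methyl (2Z)-2-(bromomethylidene)-3-[(methylsulfonyl)oxy]butanoate F11.
- DBU elimination towards the methyl group gives 6.

## Further compounds

F1 | step 4 | 3,3-dimethoxy-2,2-dimethylpropanal | COC(OC)C(C)(C)C=O
F2 | step 4 | methyl (2E,5R)-5-hydroxy-7,7-dimethoxy-6,6-dimethylhept-2-enoate | COC(OC)C(C)(C)[C@H](O)C/C=C/C(=O)OC
F3 | step 4 | methyl (2E,5R)-5-[(tert-butyldimethylsilyl)oxy]-7,7-dimethoxy-6,6-dimethylhept-2-enoate | COC(OC)C(C)(C)[C@H](O[Si](C)(C)C(C)(C)C)C/C=C/C(=O)OC
F4 | step 4 | methyl (2E,5R)-5-[(tert-butyldimethylsilyl)oxy]-6,6-dimethyl-7-oxohept-2-enoate | O=CC(C)(C)[C@H](O[Si](C)(C)C(C)(C)C)C/C=C/C(=O)OC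
F5 | step 4 | methyl (4R,6S)-4-[(tert-butyldimethylsilyl)oxy]-6-hydroxy-5,5-dimethylcyclohex-1-ene-1-carboxylate | CC1(C)[C@H](O[Si](C)(C)C(C)(C)C)CC=C(C(=O)OC)[C@H]1O
F6 | step 6 | methyl (4R,6R)-6-bromo-4-[(2-methoxy-2-oxoacetyl)oxy]-5,5-dimethylcyclohex-1-ene-1-carboxylate | CC1(C)[C@H](OC(=O)C(=O)OC)CC=C(C(=O)OC)[C@@H]1Br
F7 | step 6 | cesium 2-{[(1R,3R)-3-bromo-4-(methoxycarbonyl)-2,2-dimethylcyclohex-4-en-1-yl]oxy}-2-oxoacetate | CC1(C)[C@H](OC(=O)C(=O)[O-])CC=C(C(=O)OC)[C@@H]1Br.[Cs+]
F8 | step 10 | 2-bromo-1-[(4S,6S)-6-bromo-4-chloro-5,5-dimethylcyclohex-1-en-1-yl]ethan-1-one | CC1(C)[C@@H](Cl)CC=C(C(=O)CBr)[C@@H]1Br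
F9 | step 10 | (1R)-2-bromo-1-[(4S,6S)-6-bromo-4-chloro-5,5-dimethylcyclohex-1-en-1-yl]ethan-1-ol | CC1(C)[C@@H](Cl)CC=C([C@@H](O)CBr)[C@@H]1Br
F10 | step 3 | methyl (2Z)-2-(bromomethylidene)-3-hydroxybutanoate (racemic) | Br/C=C(/C(C)O)C(=O)OC
F11 | step 3 | methyl (2Z)-2-(bromomethylidene)-3-[(methylsulfonyl)oxy]butanoate (racemic) | Br/C=C(/C(C)OS(C)(=O)=O)C(=O)OC
A1 | alternative 1 | (1S,5S)-5-chloro-2-[(4R)-2,2-dimethyl-1,3-dioxolan-4-yl]-6,6-dimethylcyclohex-2-en-1-ol | CC1(C)[C@@H](Cl)CC=C([C@@H]2COC(C)(C)O2)[C@@H]1O
A2 | alternative 2 | methyl (3R,5S)-5-chloro-2-hydroxy-4,4-dimethyl-3-[(triisopropylsilyl)oxy]cyclohex-1-ene-1-carboxylate | CC1(C)[C@@H](Cl)CC(C(=O)OC)=C(O)[C@@H]1O[Si](C(C)C)(C(C)C)C(C)C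
A3 | alternative 3 | (4S,6S)-6-bromo-4-chloro-1-ethenyl-5,5-dimethylcyclohex-1-ene | CC1(C)[C@@H](Cl)CC=C(C=C)[C@@H]1Br
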